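**Retrosynthetic overview**
- The galloyl ester on O3' of ring B is made last, on the only free phenol of a fully benzylated 2,3-trans flavan.
- Ring C is closed last: O1–C2 forms by ionisation at C2 and capture by the C8a phenol, with C3 (S) directing C2 (R).
- Ring A is closed second and carries the strategy. Its oxygens at C5, C7 and C8a are mutually meta, and its only carbon substituent (C4 on C4a) lies between O–C5 and O–C8a. A 3-benzyloxy vinylketene plus a siloxyalkyne delivers exactly this pattern, forming C4a–C8a, C5–C6 and C8–C8a.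
- The siloxyalkyne comes from acetylide opening of an erythro epoxy silyl ether (C3–C4). C3 is set by Sharpless kinetic resolution of the ring-B vinyl carbinol, and ring B is taken from 3,4,5-trihydroxybenzaldehyde.

Key step: step 11

Remark on the chemistry: ring B is carried as its 4',5'-O-diphenylmethylene ketal with O3' as allyl ether, and 3,4,5-tris(benzyloxy)benzoic acid is taken as a purchased reagent. Flavan numbering (O1, C2–C4, C4a, C5–C8, C8a, primed ring B) is used for the open-chain intermediates as well.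

Step 1
Reactants: 1 3,4,5-trihydroxybenzaldehyde
Product: 2 7-hydroxy-2,2-diphenyl-1,3-benzodioxole-5-carbaldehyde
Conditions: Ph2CCl2, K2CO3, MeCN, rt
Reagents that add atoms: dichlorodiphenylmethane, ClC(Cl)(c1ccccc1)c1ccccc1
Why: Double O-alkylation of a vicinal diol by the gem-dichloride (catechol ketalisation) bridges O3/O4, the two possible pairings being identical by symmetry, and leaves one phenol free.

Step 2
Reactants: 2 7-hydroxy-2,2-diphenyl-1,3-benzodioxole-5-carbaldehyde
Product: 3 7-(allyloxy)-2,2-diphenyl-1,3-benzodioxole-5-carbaldehyde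
Conditions: allyl bromide, K2CO3, DMF, rt
Reagents that add atoms: allyl bromide, C=CCBr
Why: Williamson etherification of the remaining phenol installs the one ring-B protecting group that can later be removed without touching benzyl ethers or the ketal.

Step 3
Reactants: 3 7-(allyloxy)-2,2-diphenyl-1,3-benzodioxole-5-carbaldehyde
Product: 4 rac-1-[7-(allyloxy)-2,2-diphenyl-1,3-benzodioxol-5-yl]prop-2-en-1-ol
Conditions: CH2=CHMgBr, THF, −78 to 0 °C
Reagents that add atoms: vinylmagnesium bromide, C=C[Mg]Br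
Why: Grignard 1,2-addition to the aldehyde gives the racemic secondary allylic alcohol that serves as substrate for the resolution.

Step 4
Reactants: 4 rac-1-[7-(allyloxy)-2,2-diphenyl-1,3-benzodioxol-5-yl]prop-2-en-1-ol
Product: 5 (R)-[7-(allyloxy)-2,2-diphenyl-1,3-benzodioxol-5-yl][(S)-oxiran-2-yl]methanol (erythro)
Conditions: Ti(OiPr)4 (0.2 equiv), D-(−)-DIPT (0.25 equiv), t-BuOOH (0.45 equiv), 4 Å MS, CH2Cl2, −20 °C
Reagents that add atoms: tert-butyl hydroperoxide, CC(C)(C)OO
Why: In this Sharpless kinetic resolution the (S)-carbinol is the fast enantiomer with D-(−)-DIPT and is epoxidised on the catalyst-chosen alkene face to the erythro epoxy alcohol, which fixes the oxirane carbon (later C3, S); conversion is held below half so that the (R)-carbinol stays behind.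

Step 5
Reactants: 5 (R)-[7-(allyloxy)-2,2-diphenyl-1,3-benzodioxol-5-yl][(S)-oxiran-2-yl]methanol
Product: 6 tert-butyldimethylsilyl ether of 5
Conditions: TBSCl, imidazole, DMF, rt
Reagents that add atoms: tert-butyldimethylsilyl chloride, CC(C)(C)[Si](C)(C)Cl
Why: Silylation under neutral conditions protects the benzylic alcohol without forming an alkoxide, so Payne rearrangement of the epoxy alcohol is excluded.

Step 6
Reactants: 6 tert-butyldimethylsilyl ether of 5; 7 ethynyltrimethylsilane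
Product: 9 (1R,2S)-1-[7-(allyloxy)-2,2-diphenyl-1,3-benzodioxol-5-yl]-1-(tert-butyldimethylsilyloxy)-5-(trimethylsilyl)pent-4-yn-2-ol, via lithium (trimethylsilyl)acetylide 8 (not isolated)
Conditions: 7, n-BuLi, THF, −78 °C; BF3·OEt2; then 6, −78 °C
Reagents that add atoms: none
Why: BF3-promoted opening of the terminal epoxide by the lithium acetylide at its unsubstituted carbon (Yamaguchi-type alkynylation) forms C3–C4 and leaves the C3 stereocenter untouched.

Step 7
Reactants: 9 (1R,2S)-homopropargylic alcohol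
Product: 10 (1R,2S)-1-[7-(allyloxy)-2,2-diphenyl-1,3-benzodioxol-5-yl]-2-(benzyloxy)-1-(tert-butyldimethylsilyloxy)-5-(trimethylsilyl)pent-4-yne
Conditions: 2-benzyloxy-1-methylpyridinium triflate, MgO, PhCF3, 85 °C
Reagents that add atoms: 2-benzyloxy-1-methylpyridinium triflate, C[n+]1ccccc1OCc1ccccc1.[O-]S(=O)(=O)C(F)(F)F
Why: Benzyl transfer from the pyridinium salt under buffered neutral conditions etherifies the C3 alcohol and avoids the 1,2-silyl migration that an alkoxide next to the C2 silyl ether would trigger.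

Step 8
Reactants: 10 C3 benzyl ether with C-silylated alkyne
Product: 11 (1R,2S)-1-[7-(allyloxy)-2,2-diphenyl-1,3-benzodioxol-5-yl]-2-(benzyloxy)-1-(tert-butyldimethylsilyloxy)pent-4-yne
Conditions: K2CO3 (0.2 equiv), MeOH, rt
Reagents that add atoms: none
Why: Methanolysis cleaves the alkynyl C–Si bond selectively, the secondary silyl ether on oxygen being stable to K2CO3 in methanol at room temperature.

Step 9
Reactants: 11 terminal alkyne
Product: 14 (1R,2S)-1-[7-(allyloxy)-2,2-diphenyl-1,3-benzodioxol-5-yl]-2-(benzyloxy)-1-(tert-butyldimethylsilyloxy)-5-(triisopropylsilyloxy)pent-4-yne, via lithium acetylide 12 (not isolated), via lithium ynolate 13 (not isolated)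
Conditions: LiN(SiMe3)2, THF, −78 °C; LiOOtBu (from t-BuOOH + LiN(SiMe3)2), −78 to 0 °C; TIPSOTf, −78 °C
Reagents that add atoms: tert-butyl hydroperoxide, CC(C)(C)OO; triisopropylsilyl triflate, CC(C)[Si](OS(=O)(=O)C(F)(F)F)(C(C)C)C(C)C
Why: Electrophilic oxygenation of the lithium acetylide by LiOOtBu gives the lithium ynolate, which the bulky silyl triflate traps on oxygen, the established route to triisopropylsilyl ynol ethers.

Step 10
Reactants: 15 3-ethoxycyclobut-2-en-1-one
Product: 16 3-(benzyloxy)cyclobut-2-en-1-one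
Conditions: BnOH (3 equiv), CSA (5 mol %), toluene, 60 °C, reduced pressure (EtOH removed)
Reagents that add atoms: benzyl alcohol, OCc1ccccc1
Why: Acid-catalysed alkoxy exchange of a vinylogous ester (addition of BnOH at C3, loss of EtOH), as practised on squarate esters and cyclic 3-alkoxy enones, is driven forward by removal of ethanol.

Step 11
Reactants: 14 triisopropylsilyl ynol ether; 16 3-(benzyloxy)cyclobut-2-en-1-one
Product: 21 5-(benzyloxy)-2-[(2S,3R)-3-[7-(allyloxy)-2,2-diphenyl-1,3-benzodioxol-5-yl]-2-(benzyloxy)-3-(tert-butyldimethylsilyloxy)propyl]-3-(triisopropylsilyloxy)phenol, via vinylketene 17 (not isolated), via vinylcyclobutenone 18 (not isolated), via dienylketene 19 (not isolated), via cyclohexadienone 20 (not isolated)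
Conditions: toluene, 110 °C then 135 °C, sealed tube (16 in slight excess)
Reagents that add atoms: none
Why: Proposed new method: heat should open 16 by 4π electrocyclic ring opening to 3-benzyloxy vinylketene 17, whose ketene carbon is attacked by the nucleophilic chain-bearing carbon of ynol ether 14 in a [2+2] cycloaddition to give 18, and a second 4π opening to dienylketene 19, 6π electrocyclisation to 20 and tautomerisation would deliver phenol 21. The closest known reaction is the Danheiser benzannulation of 3-alkyl- and 3-aryl-cyclobutenones with triisopropylsiloxyalkynes; a 3-alkoxycyclobutenone (a vinylogous ester) has not been shown as the vinylketene source, but the 3-siloxycyclobutenone through which every siloxyalkyne benzannulation passes opens under the same conditions, which supports the proposal. Ring A is closed by this pericyclic cascade, the [2+2] step forming C4a–C8a and C5–C6 and the thermal 6π closure forming C8–C8a. No stereocenter is formed, since the sp3 centres of 18 and 20 are transient and C2 and C3 of the chain lie outside the reacting π system. The step needs regioselectivity, secured by the polarisation of the ynol ether against the electrophilic ketene carbon so that the C4 chain ends up between the new C8a–OH and C5–OTIPS, and chemoselectivity over the allyl ether and the arenes, secured by the far higher nucleophilicity of the siloxyalkyne.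

Step 12
Reactants: 21 benzannulation phenol
Product: 23 (2R,3S)-2-[7-(allyloxy)-2,2-diphenyl-1,3-benzodioxol-5-yl]-3,7-bis(benzyloxy)-5-(triisopropylsilyloxy)chromane, via benzylic cation 22 (not isolated)
Conditions: TsOH·H2O (0.3 equiv), CH2Cl2, 0 °C to rt
Reagents that add atoms: none
Why: Acid ionises the C2 silyl ether to the benzylic cation stabilised by the para oxygen of ring B, and the C8a phenol closes ring C by SN1 etherification (the known closure of 1,3-diarylpropan-1-ols to flavans), C2 being set trans to the C3 benzyloxy group because closure places the aryl group and OBn both pseudo-equatorial and reversible re-ionisation should drain the cis epimer to the diequatorial isomer.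

Step 13
Reactants: 23 5-O-silyl flavan
Product: 25 (2R,3S)-2-[7-(allyloxy)-2,2-diphenyl-1,3-benzodioxol-5-yl]-3,5,7-tris(benzyloxy)chromane, via cesium phenoxide 24 (not isolated)
Conditions: CsF, BnBr, DMF, rt
Reagents that add atoms: benzyl bromide, BrCc1ccccc1
Why: Fluoride cleaves the aryl silyl ether to the cesium phenoxide, which is benzylated in the same flask (desilylative Williamson etherification), so that no fluoride step is needed once the aryl ester is present.

Step 14
Reactants: 25 fully O-benzylated 3'-O-allyl flavan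
Product: 26 6-[(2R,3S)-3,5,7-tris(benzyloxy)chroman-2-yl]-2,2-diphenyl-1,3-benzodioxol-4-ol
Conditions: Pd(PPh3)4 (5 mol %), morpholine, THF, rt
Reagents that add atoms: none
Why: In this Tsuji–Trost deallylation zerovalent palladium ionises the aryl allyl ether and morpholine captures the allyl fragment, which frees O3' as the only hydroxyl group in the molecule.

Step 15
Reactants: 26 3'-phenol; 27 3,4,5-tris(benzyloxy)benzoic acid
Product: 28 6-[(2R,3S)-3,5,7-tris(benzyloxy)chroman-2-yl]-2,2-diphenyl-1,3-benzodioxol-4-yl 3,4,5-tris(benzyloxy)benzoate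
Conditions: EDC·HCl, DMAP, CH2Cl2, rt
Reagents that add atoms: none
Why: Steglich esterification acylates the single free phenol with the carbodiimide-activated acid under DMAP catalysis.

Step 16
Reactants: 28 protected 3'-O-gallate
Product: 29 gallocatechin 3'-O-gallate
Conditions: H2 (1 atm), Pd(OH)2/C, THF–EtOAc, rt
Reagents that add atoms: none
Why: Hydrogenolysis cleaves the six benzyl ethers and the benzhydryl-type C–O bonds of the diphenylmethylene ketal under neutral, alcohol-free conditions that should leave the aryl ester and the C2–O1 bond intact.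

**Compound list**
1 | 3,4,5-trihydroxybenzaldehyde | O=Cc1cc(O)c(O)c(O)c1 | starting material
2 | 7-hydroxy-2,2-diphenyl-1,3-benzodioxole-5-carbaldehyde | O=Cc1cc(O)c2OC(c3ccccc3)(c3ccccc3)Oc2c1 | intermediate
3 | 7-(allyloxy)-2,2-diphenyl-1,3-benzodioxole-5-carbaldehyde | O=Cc1cc(OCC=C)c2OC(c3ccccc3)(c3ccccc3)Oc2c1 | intermediate
4 | rac-1-[7-(allyloxy)-2,2-diphenyl-1,3-benzodioxol-5-yl]prop-2-en-1-ol | C=CCOc1cc(C(O)C=C)cc2c1OC(c1ccccc1)(c1ccccc1)O2 | intermediate
5 | (R)-[7-(allyloxy)-2,2-diphenyl-1,3-benzodioxol-5-yl][(S)-oxiran-2-yl]methanol | C=CCOc1cc([C@@H](O)[C@@H]2CO2)cc2c1OC(c1ccccc1)(c1ccccc1)O2 | intermediate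
6 | tert-butyldimethylsilyl ether of 5 | C=CCOc1cc([C@@H](O[Si](C)(C)C(C)(C)C)[C@@H]2CO2)cc2c1OC(c1ccccc1)(c1ccccc1)O2 | intermediate
7 | ethynyltrimethylsilane | C#C[Si](C)(C)C | starting material
8 | lithium (trimethylsilyl)acetylide (not isolated) | [Li]C#C[Si](C)(C)C | intermediate
9 | (1R,2S)-1-[7-(allyloxy)-2,2-diphenyl-1,3-benzodioxol-5-yl]-1-(tert-butyldimethylsilyloxy)-5-(trimethylsilyl)pent-4-yn-2-ol | C=CCOc1cc([C@@H](O[Si](C)(C)C(C)(C)C)[C@@H](O)CC#C[Si](C)(C)C)cc2c1OC(c1ccccc1)(c1ccccc1)O2 | intermediate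
10 | (1R,2S)-1-[7-(allyloxy)-2,2-diphenyl-1,3-benzodioxol-5-yl]-2-(benzyloxy)-1-(tert-butyldimethylsilyloxy)-5-(trimethylsilyl)pent-4-yne | C=CCOc1cc([C@@H](O[Si](C)(C)C(C)(C)C)[C@@H](OCc2ccccc2)CC#C[Si](C)(C)C)cc2c1OC(c1ccccc1)(c1ccccc1)O2 | intermediate
11 | (1R,2S)-1-[7-(allyloxy)-2,2-diphenyl-1,3-benzodioxol-5-yl]-2-(benzyloxy)-1-(tert-butyldimethylsilyloxy)pent-4-yne | C=CCOc1cc([C@@H](O[Si](C)(C)C(C)(C)C)[C@@H](OCc2ccccc2)CC#C)cc2c1OC(c1ccccc1)(c1ccccc1)O2 | intermediate
12 | lithium acetylide of 11 (not isolated) | C=CCOc1cc([C@@H](O[Si](C)(C)C(C)(C)C)[C@@H](OCc2ccccc2)CC#C[Li])cc2c1OC(c1ccccc1)(c1ccccc1)O2 | intermediate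
13 | lithium ynolate from 12 (not isolated) | C=CCOc1cc([C@@H](O[Si](C)(C)C(C)(C)C)[C@@H](OCc2ccccc2)CC#CO[Li])cc2c1OC(c1ccccc1)(c1ccccc1)O2 | intermediate
14 | (1R,2S)-1-[7-(allyloxy)-2,2-diphenyl-1,3-benzodioxol-5-yl]-2-(benzyloxy)-1-(tert-butyldimethylsilyloxy)-5-(triisopropylsilyloxy)pent-4-yne | C=CCOc1cc([C@@H](O[Si](C)(C)C(C)(C)C)[C@@H](OCc2ccccc2)CC#CO[Si](C(C)C)(C(C)C)C(C)C)cc2c1OC(c1ccccc1)(c1ccccc1)O2 | intermediate
15 | 3-ethoxycyclobut-2-en-1-one | CCOC1=CC(=O)C1 | starting material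
16 | 3-(benzyloxy)cyclobut-2-en-1-one | O=C1C=C(OCc2ccccc2)C1 | intermediate
17 | 3-(benzyloxy)buta-1,3-dien-1-one, the vinylketene (not isolated) | C=C(OCc1ccccc1)C=C=O | intermediate
18 | 4-[1-(benzyloxy)vinyl]-3-(triisopropylsilyloxy)cyclobut-2-en-1-one carrying the chain at its C2 (not isolated) | C=CCOc1cc([C@@H](O[Si](C)(C)C(C)(C)C)[C@@H](OCc2ccccc2)CC2=C(O[Si](C(C)C)(C(C)C)C(C)C)C(C(=C)OCc3ccccc3)C2=O)cc2c1OC(c1ccccc1)(c1ccccc1)O2 | intermediate
19 | dienylketene from ring opening of 18 (not isolated) | C=CCOc1cc([C@@H](O[Si](C)(C)C(C)(C)C)[C@@H](OCc2ccccc2)CC(=C=O)C(O[Si](C(C)C)(C(C)C)C(C)C)=CC(=C)OCc2ccccc2)cc2c1OC(c1ccccc1)(c1ccccc1)O2 | intermediate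
20 | 4-(benzyloxy)-2-(triisopropylsilyloxy)cyclohexa-2,4-dien-1-one-type keto tautomer of 21 (not isolated) | C=CCOc1cc([C@@H](O[Si](C)(C)C(C)(C)C)[C@@H](OCc2ccccc2)CC2=C(O[Si](C(C)C)(C(C)C)C(C)C)C=C(OCc3ccccc3)CC2=O)cc2c1OC(c1ccccc1)(c1ccccc1)O2 | intermediate
21 | 5-(benzyloxy)-2-[(2S,3R)-3-[7-(allyloxy)-2,2-diphenyl-1,3-benzodioxol-5-yl]-2-(benzyloxy)-3-(tert-butyldimethylsilyloxy)propyl]-3-(triisopropylsilyloxy)phenol | C=CCOc1cc([C@@H](O[Si](C)(C)C(C)(C)C)[C@@H](OCc2ccccc2)Cc2c(O)cc(OCc3ccccc3)cc2O[Si](C(C)C)(C(C)C)C(C)C)cc2c1OC(c1ccccc1)(c1ccccc1)O2 | intermediate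
22 | C2 benzylic cation from 21 (not isolated) | C=CCOc1cc([CH+][C@@H](OCc2ccccc2)Cc2c(O)cc(OCc3ccccc3)cc2O[Si](C(C)C)(C(C)C)C(C)C)cc2c1OC(c1ccccc1)(c1ccccc1)O2 | intermediate
23 | (2R,3S)-2-[7-(allyloxy)-2,2-diphenyl-1,3-benzodioxol-5-yl]-3,7-bis(benzyloxy)-5-(triisopropylsilyloxy)chromane | C=CCOc1cc([C@H]2Oc3cc(OCc4ccccc4)cc(O[Si](C(C)C)(C(C)C)C(C)C)c3C[C@@H]2OCc2ccccc2)cc2c1OC(c1ccccc1)(c1ccccc1)O2 | intermediate
24 | cesium 5-phenoxide of the desilylated flavan (not isolated) | [Cs+].C=CCOc1cc([C@H]2Oc3cc(OCc4ccccc4)cc([O-])c3C[C@@H]2OCc2ccccc2)cc2c1OC(c1ccccc1)(c1ccccc1)O2 | intermediate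
25 | (2R,3S)-2-[7-(allyloxy)-2,2-diphenyl-1,3-benzodioxol-5-yl]-3,5,7-tris(benzyloxy)chromane | C=CCOc1cc([C@H]2Oc3cc(OCc4ccccc4)cc(OCc4ccccc4)c3C[C@@H]2OCc2ccccc2)cc2c1OC(c1ccccc1)(c1ccccc1)O2 | intermediate
26 | 6-[(2R,3S)-3,5,7-tris(benzyloxy)chroman-2-yl]-2,2-diphenyl-1,3-benzodioxol-4-ol | Oc1cc([C@H]2Oc3cc(OCc4ccccc4)cc(OCc4ccccc4)c3C[C@@H]2OCc2ccccc2)cc2c1OC(c1ccccc1)(c1ccccc1)O2 | intermediate
27 | 3,4,5-tris(benzyloxy)benzoic acid | OC(=O)c1cc(OCc2ccccc2)c(OCc2ccccc2)c(OCc2ccccc2)c1 | starting material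
28 | 6-[(2R,3S)-3,5,7-tris(benzyloxy)chroman-2-yl]-2,2-diphenyl-1,3-benzodioxol-4-yl 3,4,5-tris(benzyloxy)benzoate | O=C(Oc1cc([C@H]2Oc3cc(OCc4ccccc4)cc(OCc4ccccc4)c3C[C@@H]2OCc2ccccc2)cc2c1OC(c1ccccc1)(c1ccccc1)O2)c1cc(OCc2ccccc2)c(OCc2ccccc2)c(OCc2ccccc2)c1 | intermediate
29 | gallocatechin 3'-O-gallate, (2R,3S) | O=C(Oc1cc([C@H]2Oc3cc(O)cc(O)c3C[C@@H]2O)cc(O)c1O)c1cc(O)c(O)c(O)c1 | target

**Step count and risks**

Total: 16 steps. Longest linear sequence: 15 steps (steps 1–9 and 11–16, from 1 to 29); step 10 is a one-step side branch.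

Steps most likely to fail:

1. Step 11 (proposed new method). The vinylogous-ester cyclobutenone may open only at temperatures at which the siloxyalkyne undergoes a 1,3-silyl shift to a silylketene, or the vinylketene may be lost to dimerisation and to O-acylation of the product phenol. The fallback uses known chemistry, buys ring A as an arene and closes ring C at O1–C8a; it sets out from 6 and comes back at 25. 1,3,5-Trifluorobenzene would be substituted twice with NaOBn (NaH, BnOH, DMF) to give 1,3-bis(benzyloxy)-5-fluorobenzene F1. NBS in MeCN should brominate it between fluorine and one benzyloxy group to give 2-bromo-1,5-bis(benzyloxy)-3-fluorobenzene F2. Bromine–lithium exchange (n-BuLi, THF, −78 °C) and BF3·OEt2-promoted opening of epoxide 6 at its terminal carbon would give the (1R,2S)-fluoroaryl alcohol F3. Benzylation as in step 7 would give the C3 benzyl ether F4, and TBAF would give the C2 alcohol F5. KH in DMF would then close O1–C8a by intramolecular SNAr, the two benzyloxy groups being meta to fluorine. Because the C2–O bond is never broken, the erythro (1R,2S) relationship maps directly onto (2R,3S), and the product is 25.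

2. Step 9. Oxygen transfer from LiOOtBu to the acetylide may stay incomplete, and the ynolate may silylate on carbon (silylketene) instead of oxygen. The fallback generates the same ynolate by sulfonate cleavage; it sets out from 11 and comes back at 14 through 13. PhI(OH)OTs would convert the terminal alkyne into the alkynyl(phenyl)iodonium tosylate F6. Catalytic CuOTf in MeCN would collapse it, with loss of iodobenzene, to the alkynyl tosylate F7. MeLi at −78 °C attacks sulfur and releases lithium ynolate 13, which is silylated with TIPSOTf as in step 9.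

3. Step 12. Capture of the C2 cation may show poor facial selectivity (2,3-cis epimer), and the cation may alkylate the electron-rich ring A of a second molecule. The fallback sets C2 by hydride delivery to a ring that is already closed; it sets out from 21 and comes back at 25. TBAF would remove both silyl groups to give the triol F8. MnO2 in CH2Cl2 would oxidise the benzylic alcohol to the aryl ketone F9, which equilibrates with its cyclic hemiketal. Et3SiH with BF3·OEt2 at −40 °C would reduce the hemiketal through the cyclic oxocarbenium ion; axial hydride delivery with the C3 benzyloxy group pseudo-equatorial should give the 2,3-trans flavan-5-ol F10, as in lactol reductions to aryl C-glycosides. BnBr and K2CO3 in DMF would then benzylate O5 and give 25.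

**Further compounds**
F1 | step 11 | 1,3-bis(benzyloxy)-5-fluorobenzene | Fc1cc(OCc2ccccc2)cc(OCc2ccccc2)c1
F2 | step 11 | 2-bromo-1,5-bis(benzyloxy)-3-fluorobenzene | Fc1cc(OCc2ccccc2)cc(OCc2ccccc2)c1Br
F3 | step 11 | (1R,2S)-1-[7-(allyloxy)-2,2-diphenyl-1,3-benzodioxol-5-yl]-3-[2,4-bis(benzyloxy)-6-fluorophenyl]-1-(tert-butyldimethylsilyloxy)propan-2-ol | C=CCOc1cc([C@@H](O[Si](C)(C)C(C)(C)C)[C@@H](O)Cc2c(F)cc(OCc3ccccc3)cc2OCc2ccccc2)cc2c1OC(c1ccccc1)(c1ccccc1)O2
F4 | step 11 | C3 benzyl ether of F3 | C=CCOc1cc([C@@H](O[Si](C)(C)C(C)(C)C)[C@@H](OCc2ccccc2)Cc2c(F)cc(OCc3ccccc3)cc2OCc2ccccc2)cc2c1OC(c1ccccc1)(c1ccccc1)O2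
F5 | step 11 | (1R,2S)-1-[7-(allyloxy)-2,2-diphenyl-1,3-benzodioxol-5-yl]-2-(benzyloxy)-3-[2,4-bis(benzyloxy)-6-fluorophenyl]propan-1-ol | C=CCOc1cc([C@@H](O)[C@@H](OCc2ccccc2)Cc2c(F)cc(OCc3ccccc3)cc2OCc2ccccc2)cc2c1OC(c1ccccc1)(c1ccccc1)O2
F6 | step 9 | alkynyl(phenyl)iodonium tosylate of 11 | C=CCOc1cc([C@@H](O[Si](C)(C)C(C)(C)C)[C@@H](OCc2ccccc2)CC#C[I+]c2ccccc2)cc2c1OC(c1ccccc1)(c1ccccc1)O2.Cc1ccc(S(=O)(=O)[O-])cc1
F7 | step 9 | alkynyl tosylate of 11 | C=CCOc1cc([C@@H](O[Si](C)(C)C(C)(C)C)[C@@H](OCc2ccccc2)CC#COS(=O)(=O)c2ccc(C)cc2)cc2c1OC(c1ccccc1)(c1ccccc1)O2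
F8 | step 12 | 2-[(2S,3R)-3-[7-(allyloxy)-2,2-diphenyl-1,3-benzodioxol-5-yl]-2-(benzyloxy)-3-hydroxypropyl]-5-(benzyloxy)benzene-1,3-diol | C=CCOc1cc([C@@H](O)[C@@H](OCc2ccccc2)Cc2c(O)cc(OCc3ccccc3)cc2O)cc2c1OC(c1ccccc1)(c1ccccc1)O2
F9 | step 12 | (S)-1-[7-(allyloxy)-2,2-diphenyl-1,3-benzodioxol-5-yl]-2-(benzyloxy)-3-[4-(benzyloxy)-2,6-dihydroxyphenyl]propan-1-one | C=CCOc1cc(C(=O)[C@@H](OCc2ccccc2)Cc2c(O)cc(OCc3ccccc3)cc2O)cc2c1OC(c1ccccc1)(c1ccccc1)O2
F10 | step 12 | (2R,3S)-2-[7-(allyloxy)-2,2-diphenyl-1,3-benzodioxol-5-yl]-3,7-bis(benzyloxy)chroman-5-ol | C=CCOc1cc([C@H]2Oc3cc(OCc4ccccc4)cc(O)c3C[C@@H]2OCc2ccccc2)cc2c1OC(c1ccccc1)(c1ccccc1)O2
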